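**Retrosynthetic overview**
- Feature: the target is a cis-fused 3,7-dioxabicyclo[3.3.0]octane, two oxolane rings sharing the C1–C5 bond, with a C2-symmetric core. The ring-fusion carbons C1 and C5 (both S) carry its chirality. C2 and C6 each hold a ring oxygen (O3, O7) and an aryl group on the convex face, so removing the aryl groups leaves two acetal carbons.
- Disconnection 1: the prenyl O–C bond, back to (−)-pinoresinol with its two homotopic phenols, and from there to its bis-silyl ether.
- Disconnection 2 (key): the C2–aryl and C6–aryl bonds together, back to the aryl-free bis-anomeric diacetate and a diarylzinc made from 4-bromo-2-methoxyphenol.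
- Disconnection 3: both oxolane rings at once, by double lactol closure of (2S,3S)-2,3-bis(hydroxymethyl)butanedial, which ozonolysis of (S,S)-trans-3,4-bis(hydroxymethyl)cyclobutene releases.
- Ring order: the four-membered ring comes first ([2+2] of maleic anhydride and dichloroethene, Zn, alkaloid desymmetrisation, epimerisation, LiAlH4). It is then cut open and the two oxolane rings close in one operation. No ring is formed after that.

Key step: step 10

Assumption: quinine is taken to open the meso anhydride in the sense that gives the (1S,4R)-hemiester. The sense is to be confirmed on the first batch, and the pseudo-enantiomer quinidine is used instead if it proves to be the opposite one.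

**Step 1**
Reactants: 1 maleic anhydride; 2 (E)-1,2-dichloroethene
Product: 3 cis-fused 6,7-dichloro-3-oxabicyclo[3.2.0]heptane-2,4-dione (mixture of C6/C7 chloride stereoisomers)
Conditions: hν (medium-pressure Hg lamp, Pyrex filter), benzophenone (cat.), EtOAc, rt
Reagents that add atoms: none
Why: Triplet-sensitised [2+2] photocycloaddition of the anhydride C=C to the alkene; the five-membered anhydride enforces the cis ring fusion, and the chloride stereoisomers do not matter because both chlorines leave in step 2.

**Step 2**
Reactants: 3 dichloro anhydride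
Product: 4 cis-cyclobut-3-ene-1,2-dicarboxylic anhydride, (1R,5S)-3-oxabicyclo[3.2.0]hept-6-ene-2,4-dione (meso)
Conditions: activated Zn dust, Ac2O, toluene, 80 °C
Reagents that add atoms: none
Why: Reductive vicinal dehalogenation with zinc should convert every dichloride isomer into the same cyclobutene, Ac2O keeps the anhydride closed, and the bicyclic frame hinders conrotatory opening of the four-membered ring at this temperature.

**Step 3**
Reactants: 4 meso cyclobutene anhydride
Product: 5 (1S,4R)-4-(methoxycarbonyl)cyclobut-2-ene-1-carboxylic acid (cis hemiester)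
Conditions: quinine (1.1 equiv), MeOH (3 equiv), toluene, −55 °C; then 2 M HCl wash (alkaloid recovered)
Reagents that add atoms: methanol, CO
Why: Cinchona-alkaloid-mediated desymmetrising alcoholysis of a meso anhydride, in which the alkaloid steers methanol to one of the two enantiotopic carbonyl groups and so makes C1 (S, acid-bearing) and C4 (R, ester-bearing) distinct.

**Step 4**
Reactants: 5 cis hemiester
Product: 6 (1S,4S)-4-(methoxycarbonyl)cyclobut-2-ene-1-carboxylic acid (trans hemiester)
Conditions: NaOMe (2.5 equiv), MeOH, 0 °C → rt, monitored and stopped at equilibrium; cold 1 M HCl; residual 5 removed by crystallisation or chromatography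
Reagents that add atoms: none
Why: Thermodynamic epimerisation through the ester enolate; the carboxylate suppresses deprotonation at C1, so only C4 inverts (R to S), which relieves the eclipsing of the two cis groups while C1 keeps the absolute configuration.

**Step 5**
Reactants: 6 trans hemiester
Product: 7 [(1S,2S)-cyclobut-3-ene-1,2-diyl]dimethanol (trans, C2-symmetric)
Conditions: LiAlH4 (excess), THF, 0 °C → rt; Na2SO4·10H2O quench, filtration
Reagents that add atoms: none
Why: Hydride reduction of ester and carboxylate to primary alcohols leaves the isolated ring alkene and both stereocentres untouched and merges the two differentiated ends into one C2-symmetric diol.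

**Step 6**
Reactants: 7 trans diol
Product: 9 (1S,5S)-3,7-dioxabicyclo[3.3.0]octane-2,6-diol (cis-fused bis-lactol; anomers interconvert; exo,exo form drawn), via dialdehyde 8 (not isolated)
Conditions: O3, CH2Cl2–MeOH (9:1), −78 °C; Me2S, −78 °C → rt; evaporation, no aqueous work-up
Reagents that add atoms: ozone, [O-][O+]=O
Why: Ozonolysis with reductive work-up cleaves the only C=C to dialdehyde 8, in which each CH2OH reaches the formyl group on the neighbouring carbon through a five-membered hemiacetal, so the (2S,3S) isomer should fold at once into the cis-fused bis-lactol and shield the enolisable C1 and C5 from epimerisation.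

**Step 7**
Reactants: 9 bis-lactol
Product: 10 (1S,2S,5S,6S)-2,6-diacetoxy-3,7-dioxabicyclo[3.3.0]octane (cis-fused, both acetates exo)
Conditions: Ac2O, pyridine, DMAP (cat.), CH2Cl2, 0 °C → rt
Reagents that add atoms: acetic anhydride, CC(=O)OC(C)=O
Why: DMAP-catalysed O-acylation of the hemiacetal hydroxyls traps the bicyclic form with the acetates mainly on the less crowded convex face, and any endo anomer is just as usable because step 10 passes through the planar cation.

**Step 8**
Reactants: 11 4-bromo-2-methoxyphenol
Product: 12 (4-bromo-2-methoxyphenoxy)(tert-butyl)dimethylsilane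
Conditions: TBSCl, imidazole, DMF, rt
Reagents that add atoms: tert-butyldimethylsilyl chloride, CC(C)(C)[Si](C)(C)Cl
Why: Imidazole-promoted silylation of a phenol masks the acidic OH ahead of the metalation.

**Step 9**
Reactants: 12 aryl bromide (2 equiv per zinc)
Product: 14 bis[4-(tert-butyldimethylsilyloxy)-3-methoxyphenyl]zinc, via aryllithium 13 (not isolated)
Conditions: n-BuLi (1.05 equiv), THF, −78 °C; ZnCl2 (0.5 equiv), −78 °C → rt; THF exchanged for toluene, used as a solution
Reagents that add atoms: zinc dichloride, Cl[Zn]Cl
Why: Bromine–lithium exchange followed by transmetalation with half an equivalent of ZnCl2 gives the diarylzinc, and removal of THF keeps the Lewis acid of step 10 free for the acetates.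

**Step 10**
Reactants: 10 bis-anomeric diacetate; 14 diarylzinc
Product: 16 (1S,2R,5S,6R)-2,6-bis[4-(tert-butyldimethylsilyloxy)-3-methoxyphenyl]-3,7-dioxabicyclo[3.3.0]octane (bis-TBS ether of (−)-pinoresinol), via monoaryl monoacetate 15 (not isolated)
Conditions: 14 (2.5 equiv), BF3·OEt2 (3 equiv), CH2Cl2–toluene, −78 → −30 °C; Et3N, then sat. aq. NaHCO3 at −30 °C
Reagents that add atoms: none
Why: BF3·OEt2 takes off one anomeric acetate to leave a cis-fused bicyclic oxocarbenium ion (C2=O3+), which is captured at C2 by the zinc-bound ipso carbon of 14 (made more nucleophilic by the para silyloxy group) to give 15, and the acetate at C6 then ionises and reacts alike. The closest known reaction type is the Lewis-acid-mediated substitution of alpha-acyloxy ethers (2-acyloxytetrahydrofurans, glycosyl donors) by diorganozinc and arylzinc reagents. No ring is closed: two C(sp3)–C(aryl) bonds are formed on the intact bicycle. The new stereocentres C2 and C6 (both R) are controlled by the fixed ring fusion C1/C5, because the second oxolane ring roofs the concave face of the V-shaped cation and the aryl group can only come in from the convex face, cis to the ring-fusion hydrogens. The step needs facial selectivity twice, exocyclic rather than endocyclic C–O ionisation, and survival of the product; the fold of the bicycle secures the first, the better leaving ability of the BF3-bound acetate the second, and both anomers of 10 funnel into the same cation. Low temperature and a cold amine quench are meant to keep the electron-rich benzylic ethers of 16 from ionising again, which would scramble C2 and C6.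

**Step 11**
Reactants: 16 bis-TBS ether
Product: 17 (−)-pinoresinol, (1S,2R,5S,6R)-2,6-bis(4-hydroxy-3-methoxyphenyl)-3,7-dioxabicyclo[3.3.0]octane
Conditions: TBAF (2.2 equiv), AcOH (2.2 equiv), THF, 0 °C
Reagents that add atoms: none
Why: Fluoride-driven cleavage of the aryl silyl ethers under acetic acid buffering frees both phenols under near-neutral conditions that leave the four stereocentres alone.

**Step 12**
Reactants: 17 (−)-pinoresinol; 18 prenyl bromide (1-bromo-3-methylbut-2-ene)
Product: 19 target, (1S,2R,5S,6R)-2-(4-hydroxy-3-methoxyphenyl)-6-[3-methoxy-4-(3-methylbut-2-enyloxy)phenyl]-3,7-dioxabicyclo[3.3.0]octane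
Conditions: 18 (0.9 equiv), K2CO3 (1.2 equiv), acetone, rt, N2; chromatography, recovered 17 recycled
Reagents that add atoms: none
Why: Williamson ether synthesis (SN2 at the primary allylic bromide) on one of two homotopic, remote phenols, so mono-alkylation follows statistics and the bromide is kept limiting to hold back the bis-ether.

**Compound list**
1 | maleic anhydride | O=C1OC(=O)C=C1 | starting material
2 | (E)-1,2-dichloroethene | Cl/C=C/Cl | starting material
3 | cis-fused 6,7-dichloro-3-oxabicyclo[3.2.0]heptane-2,4-dione (chloride stereoisomers) | O=C1OC(=O)[C@@H]2C(Cl)C(Cl)[C@H]12 | intermediate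
4 | cis-cyclobut-3-ene-1,2-dicarboxylic anhydride (meso) | O=C1OC(=O)[C@@H]2C=C[C@H]12 | intermediate
5 | (1S,4R)-4-(methoxycarbonyl)cyclobut-2-ene-1-carboxylic acid | COC(=O)[C@@H]1C=C[C@@H]1C(=O)O | intermediate
6 | (1S,4S)-4-(methoxycarbonyl)cyclobut-2-ene-1-carboxylic acid | COC(=O)[C@H]1C=C[C@@H]1C(=O)O | intermediate
7 | [(1S,2S)-cyclobut-3-ene-1,2-diyl]dimethanol | OC[C@H]1C=C[C@@H]1CO | intermediate
8 | (2S,3S)-2,3-bis(hydroxymethyl)butanedial (not isolated) | O=C[C@H](CO)[C@@H](CO)C=O | intermediate
9 | (1S,5S)-3,7-dioxabicyclo[3.3.0]octane-2,6-diol (exo,exo anomer drawn) | O[C@@H]1OC[C@@H]2[C@H]1CO[C@H]2O | intermediate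
10 | (1S,2S,5S,6S)-2,6-diacetoxy-3,7-dioxabicyclo[3.3.0]octane | CC(=O)O[C@@H]1OC[C@@H]2[C@H]1CO[C@H]2OC(C)=O | intermediate
11 | 4-bromo-2-methoxyphenol | COc1cc(Br)ccc1O | starting material
12 | (4-bromo-2-methoxyphenoxy)(tert-butyl)dimethylsilane | COc1cc(Br)ccc1O[Si](C)(C)C(C)(C)C | intermediate
13 | [4-(tert-butyldimethylsilyloxy)-3-methoxyphenyl]lithium (not isolated) | [Li]c1ccc(O[Si](C)(C)C(C)(C)C)c(OC)c1 | intermediate
14 | bis[4-(tert-butyldimethylsilyloxy)-3-methoxyphenyl]zinc | COc1cc(ccc1O[Si](C)(C)C(C)(C)C)[Zn]c1ccc(O[Si](C)(C)C(C)(C)C)c(OC)c1 | intermediate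
15 | exo-6-aryl-exo-2-acetoxy-3,7-dioxabicyclo[3.3.0]octane, aryl = 4-(tert-butyldimethylsilyloxy)-3-methoxyphenyl (not isolated) | CC(=O)O[C@@H]1OC[C@@H]2[C@H]1CO[C@H]2c3ccc(O[Si](C)(C)C(C)(C)C)c(OC)c3 | intermediate
16 | bis-TBS ether of (−)-pinoresinol | COc1cc([C@@H]2OC[C@@H]3[C@H]2CO[C@H]3c2ccc(O[Si](C)(C)C(C)(C)C)c(OC)c2)ccc1O[Si](C)(C)C(C)(C)C | intermediate
17 | (−)-pinoresinol | COc1cc([C@@H]2OC[C@@H]3[C@H]2CO[C@H]3c2ccc(O)c(OC)c2)ccc1O | intermediate
18 | prenyl bromide | CC(C)=CCBr | starting material
19 | mono-O-prenyl-(−)-pinoresinol (CNP0185952.2) | COc1cc([C@@H]2OC[C@@H]3[C@H]2CO[C@H]3c2ccc(OCC=C(C)C)c(OC)c2)ccc1O | target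

**Step count**
Total step count: 12. Longest linear sequence: 10 (steps 1–7, then 10–12). The aryl branch (steps 8–9) joins at step 10.

**Steps most likely to fail**

Step 10. Several processes could undermine this step:
- Aryl transfer from zinc to boron may outrun capture of the cation.
- Ionisation may take the endocyclic C–O bond.
- Facial selectivity at the second cation may be incomplete.
- The Lewis acid may re-ionise the new benzylic ethers and scramble C2 and C6.

The fallback gives up the oxocarbenium arylation for carbonyl addition followed by benzylic cycloetherification. It sets out from 9, which is treated with an excess of aryllithium 13 (about 5 equiv, THF, −78 → 0 °C). Two equivalents deprotonate the lactols, and two add to the open hydroxy-aldehyde forms. This gives (2S,3S)-1,4-bis[4-(tert-butyldimethylsilyloxy)-3-methoxyphenyl]-2,3-bis(hydroxymethyl)butane-1,4-diol F1 as a mixture of carbinol epimers. Brief exposure to catalytic camphorsulfonic acid in CH2Cl2 at low temperature should ionise the benzylic alcohols to para-silyloxybenzyl cations. The CH2OH of the neighbouring carbon captures each cation, with the aryl group trans to the adjacent ring substituent, so both carbinol epimers converge. The route is rejoined at 16.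

Step 4. Several processes could undermine this step:
- Gamma-protonation of the dienolate may move the ring double bond into conjugation with the ester.
- Methoxide may add to that conjugated isomer.
- The cis-to-trans conversion may stay incomplete.
- Optical purity may leak away through a transient anhydride.

The fallback builds the trans relationship directly by an auxiliary-controlled cycloaddition instead of by inversion. It sets out from 1 and runs as follows.
- Esterification with (−)-menthol (p-TsOH, toluene, azeotropic removal of water) gives di-(−)-menthyl maleate F2.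
- Catalytic morpholine isomerises this to di-(−)-menthyl fumarate F3.
- The Et2AlCl-promoted [2+2] cycloaddition with 1,1-dimethoxyethene (toluene–hexane, −78 °C) gives di-(−)-menthyl (1S,2R)-3,3-dimethoxycyclobutane-1,2-dicarboxylate F4, which is purified by crystallisation.
- LiAlH4 gives (1S,2S)-3,3-dimethoxycyclobutane-1,2-dimethanol F5.
- TBDPSCl and imidazole give the bis-TBDPS ether ketal F6.
- Aqueous H2SO4 in MeCN unmasks (2S,3S)-2,3-bis(tert-butyldiphenylsilyloxymethyl)cyclobutanone F7.
- TsNHNH2 gives the tosylhydrazone F8.
- A Shapiro reaction (n-BuLi, TMEDA, then water) deprotonates the unsubstituted ring methylene and gives (3S,4S)-3,4-bis(tert-butyldiphenylsilyloxymethyl)cyclobutene F9.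
- TBAF brings the route back at 7.

Step 12. Over-alkylation to the bis-ether, a difficult separation of the three phenol and ether species, or some C-prenylation of the phenoxide may eat into the material at the last stage. The fallback breaks the symmetry by a reversible deprotection and not by the irreversible alkylation. It sets out from 16, which is treated with one equivalent of TBAF/AcOH at low temperature to give the mono-TBS ether of (−)-pinoresinol F10. Unreacted 16 is reused and 17 can be silylated again. F10 has a single free phenol and is alkylated to completion with excess 18 and K2CO3, which gives the mono-TBS mono-prenyl ether F11. TBAF/AcOH then returns the route at 19.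

**Further compounds**
F1 | step 10 | (2S,3S)-1,4-bis[4-(tert-butyldimethylsilyloxy)-3-methoxyphenyl]-2,3-bis(hydroxymethyl)butane-1,4-diol (carbinol epimers) | COc1cc(C(O)[C@H](CO)[C@@H](CO)C(O)c2ccc(O[Si](C)(C)C(C)(C)C)c(OC)c2)ccc1O[Si](C)(C)C(C)(C)C
F2 | step 4 | di-(−)-menthyl maleate | CC(C)[C@@H]1CC[C@@H](C)C[C@H]1OC(=O)/C=C\C(=O)O[C@@H]1C[C@H](C)CC[C@H]1C(C)C
F3 | step 4 | di-(−)-menthyl fumarate | CC(C)[C@@H]1CC[C@@H](C)C[C@H]1OC(=O)/C=C/C(=O)O[C@@H]1C[C@H](C)CC[C@H]1C(C)C
F4 | step 4 | di-(−)-menthyl (1S,2R)-3,3-dimethoxycyclobutane-1,2-dicarboxylate | CC(C)[C@@H]1CC[C@@H](C)C[C@H]1OC(=O)[C@H]2C(OC)(OC)C[C@@H]2C(=O)O[C@@H]1C[C@H](C)CC[C@H]1C(C)C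
F5 | step 4 | (1S,2S)-3,3-dimethoxycyclobutane-1,2-dimethanol | OC[C@H]1C(OC)(OC)C[C@@H]1CO
F6 | step 4 | bis-TBDPS ether of F5 | CC(C)(C)[Si](c1ccccc1)(c1ccccc1)OC[C@H]2C(OC)(OC)C[C@@H]2CO[Si](c1ccccc1)(c1ccccc1)C(C)(C)C
F7 | step 4 | (2S,3S)-2,3-bis(tert-butyldiphenylsilyloxymethyl)cyclobutanone | CC(C)(C)[Si](c1ccccc1)(c1ccccc1)OC[C@H]2C(=O)C[C@@H]2CO[Si](c1ccccc1)(c1ccccc1)C(C)(C)C
F8 | step 4 | tosylhydrazone of F7 | CC(C)(C)[Si](c1ccccc1)(c1ccccc1)OC[C@H]2C(=NNS(=O)(=O)c1ccc(C)cc1)C[C@@H]2CO[Si](c1ccccc1)(c1ccccc1)C(C)(C)C
F9 | step 4 | (3S,4S)-3,4-bis(tert-butyldiphenylsilyloxymethyl)cyclobutene | CC(C)(C)[Si](c1ccccc1)(c1ccccc1)OC[C@H]2C=C[C@@H]2CO[Si](c1ccccc1)(c1ccccc1)C(C)(C)C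
F10 | step 12 | mono-TBS ether of (−)-pinoresinol | COc1cc([C@@H]2OC[C@@H]3[C@H]2CO[C@H]3c2ccc(O[Si](C)(C)C(C)(C)C)c(OC)c2)ccc1O
F11 | step 12 | mono-TBS mono-prenyl ether of (−)-pinoresinol | COc1cc([C@@H]2OC[C@@H]3[C@H]2CO[C@H]3c2ccc(OCC=C(C)C)c(OC)c2)ccc1O[Si](C)(C)C(C)(C)C
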